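(The data were generated by integration for an exercise; the scatter is artificial.)

I had no rate constants for larch, and your quick number needed none, nor did your hunch that more free catalyst would carry the flask further. I wrote instead the balance of the reagent, charged in less than the substrate (15.6 mM against 26 mM).

| flask | substrate | reagent | free catalyst | temperature | remark | time |
|---|---|---|---|---|---|---|
| larch | 26 mM | 15.6 mM | 3.9 mM | 110 °C | the very flask that is asked about, followed so far |  |
| ash | 26 mM | 15.6 mM | 1.9 mM | 95 °C | run made earlier |  |
| flask | 26 mM | 15.6 mM | 3.9 mM | 110 °C |  | 8.0 d |

| run | time / h | target / % | substrate / % |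
|---|---|---|---|
| larch | 25.0 | 45.8 | 39.7 |
| larch | 72.0 | 35.5 | 39.2 |
| larch | 120 | 32.7 | 40.6 |
| larch | 192 | 33.2 | 40.8 |
| ash | 8.00 | 7.5 | 89.5 |
| ash | 20.0 | 21.7 | 76.1 |
| ash | 40.0 | 41.0 | 56.3 |
| ash | 60.0 | 50.3 | 42.6 |

(readings scatter by 0.5 percentage points)

- dusk: at 8.0 d add reagent, 50.0% of the amount charged, then wait 4.0 d
- spring: at 8.0 d take out 90% of the target then present, then wait 4.0 d
- summer: at 8.0 d add free catalyst, 50.0% of the amount charged, then wait 4.0 d
- autumn: at 8.0 d raise the temperature by 20 K, then wait 4.0 d
- midnight: change nothing and wait 4.0 d more

- what is taken out of target is counted as made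
- additions bring no volume worth counting

* target, in percent of the substrate first charged, at 8.0 d
* the option that brings most further target ("none" if no option brings more than 2 percentage points) (dusk / spring / summer / autumn / midnight / none)
* target present, with what was taken out counted in, in percent of the substrate first charged, after summer
* target present, with what was taken out counted in, in percent of the substrate first charged, after midnight

If each substrate takes one reagent, the share of substrate that can react is [reagent] charged over [substrate] charged, which I called the reagent ceiling, 60.0%; it is the limiting reagent put as one number. In larch the substrate lost by the last reading was 59.2%, close to that ceiling. Target still moved, from 45.8% to 33.2%, and that last reading stood 0.5 percentage points above the one before, which is one scatter. So I committed to 33.2%, a share of the ceiling of 55.3%, as read. Free catalyst adds no reagent, so I left the ceiling alone for summer and gave summer and midnight that same number. Dusk lifts the ceiling to 90.0%, and at the same share I expected 49.8% of target, a gain of 17 points. On a repeat, I said, substrate tests the ceiling and target shows the split.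

The forecast gave 33%, chose dusk, and put 33% after summer and 33% after midnight, on the ground that “Substrate stalls at about 40% in larch, exactly where the reagent runs out”.

The flask gave 32.5%, with dusk best at 17 points further, 32.4% after summer and 32.4% after midnight.

    substrate + catalyst intermediate B → catalyst intermediate C (k = 170 M⁻¹ h⁻¹, Ea = 82.0 kJ mol⁻¹)
    catalyst intermediate C → catalyst intermediate D (k = 31.0 h⁻¹, Ea = 92.0 kJ mol⁻¹)
    reagent + free catalyst → catalyst intermediate A (k = 270 M⁻¹ h⁻¹, Ea = 76.0 kJ mol⁻¹)
    catalyst intermediate A → by-product + catalyst intermediate B (k = 1.50 h⁻¹, Ea = 115 kJ mol⁻¹)
    catalyst intermediate D → free catalyst + target (k = 4.20 h⁻¹, Ea = 124 kJ mol⁻¹)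
    target ⇌ isomer of the product (K = 0.850, k = 0.0170 h⁻¹, Ea = 119 kJ mol⁻¹, ΔH = −8.00 kJ mol⁻¹)
    (constants at 110 °C)

The forecast's 33% would have been wrong with the same charges and another split: the neighbour run at 85 °C held 50.5% of target and 9.50% of isomer of the product, with 40% of substrate left. In the flask at 192 h, target and isomer of the product together made 60.0%, the ceiling of 60.0%. With 44 mM of substrate the ceiling is 35.5%, and that neighbour held 19.2% of target, 16.3% of isomer of the product and 65% of substrate.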